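**Retrosynthetic overview**
Locants: oxane O1, C2 (Me, C1′), C3 (OAc), C4, C5 (Br), C6 (Me2); carbocycle C1′ (on C2), C2′, C3′ (Br), C4′ (Me, Cl), C5′, C6′ (OH).
Feature used: C1′ and C6′ are the α-carbon and carbonyl carbon of an (oxan-2-yl)acetaldehyde, and C2′–C5′ are the four carbons of methyl vinyl ketone with its carbonyl at C4′; the carbocycle is cut at C1′–C2′ (Michael) and C5′–C6′ (aldol).
After the annulation: C4′ ketone → C3′=C4′ methyl alkene (enol triflate, Negishi) → cis-diol → cyclic sulfate → bromide at C3′ (inversion) → chloride at C4′ (retention through the bromine-bridged cation).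
Before it: sulcatone → α-hydroxylation (C3) → chelation-controlled allylation (C2) → acetylation → 6-endo bromoetherification (O1–C6, C5–Br) → ozonolysis.
Ring order: oxane first (step 4), carbocycle second (step 6).

Key step: step 6

Remark: "Ox" is the (2S,3S,5S)-3-acetoxy-5-bromo-2,6,6-trimethyloxan-2-yl group; "lower face" of the carbocycle is the face opposite the C1′–Ox and C6′–O bonds.
Assumption: both enantiomers of proline and of α,α-diphenylprolinol trimethylsilyl ether are taken as commercial catalysts.

Step 1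
Reactants: 1 6-methylhept-5-en-2-one (sulcatone)
Product: 3 (S)-3-hydroxy-6-methylhept-5-en-2-one, via anilinooxy ketone 2 (not isolated)
Conditions: D-proline (20 mol %), PhNO (1 equiv, slow addition), 1 (3 equiv), DMSO, rt; then CuSO4·5H2O (30 mol %), MeOH, 0 °C
Reagents that add atoms: nitrosobenzene, O=Nc1ccccc1
Why: Proline-catalysed α-aminoxylation (O-selective nitroso aldol) of the enamine formed on the methylene side of the methyl ketone, where the carboxylic acid delivers nitrosobenzene to the face that gives 3S with D-proline, followed by copper-catalysed N–O cleavage that leaves the stereocentre untouched; slow addition to excess ketone keeps the prenyl alkene out of a nitroso-ene reaction.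

Step 2
Reactants: 3 (S)-3-hydroxy-6-methylhept-5-en-2-one; 4 allyl bromide
Product: 5 (4S,5S)-4,8-dimethylnona-1,7-diene-4,5-diol
Conditions: In powder (1.5 equiv), 4 (2 equiv), THF/H2O 1:1, rt
Reagents that add atoms: none
Why: Barbier-type allylation with allylindium, in which the free α-hydroxyl and the carbonyl oxygen chelate indium and allyl enters the chelate from the face carrying H (chelation control), setting 4S so that allyl and the C5 oxygen become cis on the oxane; indium is chosen because allylmagnesium halides respond poorly to chelation.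

Step 3
Reactants: 5 (4S,5S)-4,8-dimethylnona-1,7-diene-4,5-diol
Product: 6 (4S,5S)-4-hydroxy-4,8-dimethylnona-1,7-dien-5-yl acetate
Conditions: Ac2O (1.2 equiv), pyridine, DMAP (5 mol %), CH2Cl2, 0 °C
Reagents that add atoms: acetic anhydride, CC(=O)OC(C)=O
Why: DMAP-catalysed acylation is much faster at the secondary than at the tertiary hydroxyl, so the tertiary OH stays free as the nucleophile of step 4; no stereocentre changes.

Step 4
Reactants: 6 (4S,5S)-4-hydroxy-4,8-dimethylnona-1,7-dien-5-yl acetate
Product: 7 (2S,3S,5S)-5-bromo-2,6,6-trimethyl-2-(prop-2-en-1-yl)oxan-3-yl acetate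
Conditions: TBCO (1.1 equiv), MeNO2, 0 °C → rt, dark
Reagents that add atoms: 2,4,4,6-tetrabromocyclohexa-2,5-dien-1-one, O=C1C(Br)=CC(Br)(Br)C=C1Br
Why: Bromoetherification: Br+ adds to the trisubstituted alkene and the tertiary hydroxyl opens the bromonium at its tertiary carbon (6-endo, Markovnikov) anti to bromine through a chair with C5–Br equatorial, the C3 acetoxy group axial next to the quaternary C2 and allyl equatorial, which places Br trans to OAc (5S); the C5 epimer and the 5-exo oxolane are expected as minor by-products to be removed by chromatography.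

Step 5
Reactants: 7 (2S,3S,5S)-5-bromo-2,6,6-trimethyl-2-(prop-2-en-1-yl)oxan-3-yl acetate
Product: 9 (2S,3S,5S)-5-bromo-2,6,6-trimethyl-2-(2-oxoethyl)oxan-3-yl acetate (Ox–CH2–CHO), via ozonide 8 (not isolated)
Conditions: O3, CH2Cl2, −78 °C; then PPh3, −78 °C → rt
Reagents that add atoms: ozone, [O-][O+]=O
Why: Ozonolysis with reductive work-up cleaves the only remaining C=C under neutral conditions that tolerate the bromide, the acetate and the β-alkoxy aldehyde; no stereocentre is touched.

Step 6
Reactants: 9 Ox–CH2–CHO; 10 methyl vinyl ketone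
Product: 12 (3R,4S)-3-hydroxy-4-Ox-cyclohexan-1-one (cis-ketol, 1′S,6′R), via keto-aldehyde 11 (not isolated)
Conditions: (R)-α,α-diphenylprolinol TMS ether (20 mol %), ethyl 3,4-dihydroxybenzoate (20 mol %), 10 (3 equiv), CHCl3, 4 °C → rt; volatiles removed in vacuo; then D-proline (30 mol %), DMSO, rt
Reagents that add atoms: none
Why: The (R)-diarylprolinol silyl ether condenses with 9 to the E-enamine, whose C1′ adds to catechol-activated 10 from the face away from the CPh2OTMS group and is hydrolysed to 11, after which D-proline forms the methyl-side enamine of the ketone (C5′), which attacks the aldehyde carbon C6′ and is hydrolysed to 12. The closest known reactions are the diarylprolinol-ether-catalysed Michael addition of aldehydes to vinyl ketones and the proline-catalysed intramolecular enolexo aldolisation, together an organocatalytic Robinson-type annulation stopped before dehydration. The carbocycle closes in a 6-(enolexo)-exo-trig mode, the alternative closures from C3′ or from the aldehyde α-carbon leading only to four-membered rings. C1′ (1′S) is set by the catalyst: the (S)-catalyst gives 2R in the aldehyde–nitroalkene reference reaction, so the (R)-catalyst delivers the enone to the enamine face required here, with the neighbouring quaternary C2 only a matched or mismatched bystander. C6′ (6′R) is set by substrate and promoter together: in the chair the Ox group on C1′ is equatorial and the aldehyde oxygen, hydrogen-bonded to the proline carboxyl, is axial, which gives the cis-ketol, and D-proline is the enantiomer whose carboxyl-directed face of attack fits this chair. The step needs a single enamine and configurational stability at C2 and C1′, secured because the only enolisable position of 9 is a methylene next to the fully substituted C2 and because the α-branched aldehyde of 11 is too hindered to re-form an enamine.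

Step 7
Reactants: 12 (3R,4S)-3-hydroxy-4-Ox-cyclohexan-1-one
Product: 13 (3R,4S)-3-(tert-butyldimethylsilyloxy)-4-Ox-cyclohexan-1-one
Conditions: TBSOTf (1.3 equiv), 2,6-lutidine, CH2Cl2, −78 °C
Reagents that add atoms: tert-butyldimethylsilyl trifluoromethanesulfonate, CC(C)(C)[Si](C)(C)OS(=O)(=O)C(F)(F)F
Why: Silylation with the silyl triflate and a hindered pyridine at low temperature protects the axial secondary alcohol of the β-ketol without retro-aldol cleavage or dehydration; no stereocentre changes.

Step 8
Reactants: 13 (3R,4S)-3-(tert-butyldimethylsilyloxy)-4-Ox-cyclohexan-1-one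
Product: 15 (4S,5R)-5-(tert-butyldimethylsilyloxy)-4-Ox-cyclohex-1-en-1-yl trifluoromethanesulfonate (C3′=C4′), via lithium enolate 14 (not isolated)
Conditions: LiHMDS (1.05 equiv), THF, −78 °C; then PhNTf2, −78 → 0 °C
Reagents that add atoms: N-phenylbis(trifluoromethanesulfonimide), O=S(=O)(N(c1ccccc1)S(=O)(=O)C(F)(F)F)C(F)(F)F
Why: Kinetic deprotonation by the hindered amide should occur at C3′, the α-methylene remote from the silyloxy-bearing C6′ (steric shielding of C5′ and the usual distal enolisation of β-oxygenated ketones), and at the ketone in preference to the less acidic acetate; O-sulfonylation then fixes the C3′=C4′ enol triflate.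

Step 9
Reactants: 15 enol triflate
Product: 16 (1′S,6′R)-1′-Ox-6′-(tert-butyldimethylsilyloxy)-4′-methylcyclohex-3′-ene
Conditions: MeZnCl (2 equiv), Pd(PPh3)4 (5 mol %), THF, rt → 40 °C
Reagents that add atoms: methylzinc chloride, C[Zn]Cl
Why: Negishi coupling (oxidative addition to the alkenyl triflate, transmetalation, reductive elimination) replaces OTf by CH3 without moving the double bond, and the organozinc leaves the acetate and the hindered secondary alkyl bromide alone.

Step 10
Reactants: 16 methyl alkene
Product: 17 (1′S,3′S,4′R,6′R)-1′-Ox-6′-(tert-butyldimethylsilyloxy)-4′-methylcyclohexane-3′,4′-diol (both OH on the lower face)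
Conditions: OsO4 (5 mol %), NMO (1.5 equiv), acetone/H2O 4:1, rt
Reagents that add atoms: osmium tetroxide (catalytic), O=[Os](=O)(=O)=O; N-methylmorpholine N-oxide, C[N+]1([O-])CCOCC1; water, O
Why: Catalytic syn-dihydroxylation (Upjohn conditions) from the face opposite the axial C6′ silyloxy group, which blocks the other face of C4′ in a 1,3-diaxial sense, so both new hydroxyls are trans to the C6′ oxygen (3′S,4′R) and the methyl group ends syn to it as in the target.

Step 11
Reactants: 17 diol
Product: 19 3′,4′-cyclic sulfate of 17, via cyclic sulfite 18 (not isolated)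
Conditions: SOCl2, Et3N, CH2Cl2, 0 °C; then RuCl3·xH2O (1 mol %), NaIO4, MeCN/H2O, 0 °C
Reagents that add atoms: thionyl chloride, O=S(Cl)Cl; sodium periodate, [Na+].[O-][I](=O)(=O)=O
Why: Cyclic sulfate formation from a 1,2-diol: thionyl chloride closes the cyclic sulfite and catalytic ruthenium tetroxide oxidises sulfur(IV) to sulfur(VI) without touching carbon stereocentres; the oxane has no C–H next to its oxygen for the oxidant to attack.

Step 12
Reactants: 19 cyclic sulfate
Product: 21 (1′S,3′R,4′R,6′R)-3′-bromo-1′-Ox-6′-(tert-butyldimethylsilyloxy)-4′-methylcyclohexan-4′-ol, via lithium bromoalkyl sulfate 20 (not isolated)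
Conditions: LiBr (3 equiv), THF, 50 °C; then H2SO4 (cat.), H2O (2 equiv), THF, rt
Reagents that add atoms: lithium bromide, [Li+].[Br-]
Why: Nucleophilic opening of the cyclic sulfate: bromide attacks the secondary C3′ by SN2 with inversion (Br now cis to the Ox group) in preference to the tertiary C4′, and acid-catalysed hydrolysis of the sulfate monoester by S–O cleavage frees the tertiary alcohol with C4′ unchanged.

Step 13
Reactants: 21 bromohydrin
Product: 23 6′-O-tert-butyldimethylsilyl ether of the target (1′S,3′R,4′R,6′R), via chlorosulfite 22 (not isolated)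
Conditions: SOCl2 (2 equiv), 2,6-di-tert-butyl-4-methylpyridine (2.5 equiv), CH2Cl2, −40 → 0 °C
Reagents that add atoms: thionyl chloride, O=S(Cl)Cl
Why: Deoxychlorination with retention: the chlorosulfite ionises at the tertiary C4′, the vicinal bromine on the opposite face bridges the cation (neighbouring-group participation, the classical retention of β-bromo alcohols), and chloride opens the bromonium at its tertiary carbon anti to bromine, on the face oxygen left from and away from the axial C6′ silyloxy group, giving the trans-diequatorial bromide/chloride (4′R); the hindered pyridine traps HCl so the silyl ether survives.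

Step 14
Reactants: 23 silyl ether of the target
Product: 24 CNP0166766.1, (2S,3S,5S)-5-bromo-2-[(1S,2R,4R,5R)-5-bromo-4-chloro-2-hydroxy-4-methylcyclohexyl]-2,6,6-trimethyloxan-3-yl acetate
Conditions: HF·pyridine, pyridine, THF, 0 °C → rt
Reagents that add atoms: none
Why: Fluoride-mediated desilylation under mildly acidic conditions frees the C6′ hydroxyl without acetate migration or hydrolysis and without elimination of the tertiary chloride or the secondary bromides; no stereocentre changes.

**Compound list**
1 | 6-methylhept-5-en-2-one (sulcatone) | CC(C)=CCCC(C)=O | starting material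
2 | (3S)-3-(anilinooxy)-6-methylhept-5-en-2-one | CC(=O)[C@@H](ONc1ccccc1)CC=C(C)C | intermediate (not isolated)
3 | (S)-3-hydroxy-6-methylhept-5-en-2-one | CC(=O)[C@@H](O)CC=C(C)C | intermediate
4 | allyl bromide | C=CCBr | starting material
5 | (4S,5S)-4,8-dimethylnona-1,7-diene-4,5-diol | C=CC[C@](C)(O)[C@@H](O)CC=C(C)C | intermediate
6 | (4S,5S)-4-hydroxy-4,8-dimethylnona-1,7-dien-5-yl acetate | C=CC[C@](C)(O)[C@@H](OC(C)=O)CC=C(C)C | intermediate
7 | (2S,3S,5S)-5-bromo-2,6,6-trimethyl-2-(prop-2-en-1-yl)oxan-3-yl acetate | CC(=O)O[C@H]1C[C@H](Br)C(C)(C)O[C@@]1(C)CC=C | intermediate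
8 | ozonide of 7, (2S,3S,5S)-5-bromo-2,6,6-trimethyl-2-(1,2,4-trioxolan-3-ylmethyl)oxan-3-yl acetate | CC(=O)O[C@H]1C[C@H](Br)C(C)(C)O[C@@]1(C)CC1OCOO1 | intermediate (not isolated)
9 | (2S,3S,5S)-5-bromo-2,6,6-trimethyl-2-(2-oxoethyl)oxan-3-yl acetate | CC(=O)O[C@H]1C[C@H](Br)C(C)(C)O[C@@]1(C)CC=O | intermediate (key-step precursor)
10 | methyl vinyl ketone | CC(=O)C=C | starting material
11 | (2S,3S,5S)-5-bromo-2-[(2R)-1,5-dioxohexan-2-yl]-2,6,6-trimethyloxan-3-yl acetate | CC(=O)O[C@H]1C[C@H](Br)C(C)(C)O[C@@]1(C)[C@H](C=O)CCC(C)=O | intermediate (not isolated)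
12 | (2S,3S,5S)-5-bromo-2-[(1S,2R)-2-hydroxy-4-oxocyclohexyl]-2,6,6-trimethyloxan-3-yl acetate | CC(=O)O[C@H]1C[C@H](Br)C(C)(C)O[C@@]1(C)[C@H]1CCC(=O)C[C@H]1O | intermediate (key-step product)
13 | 6′-O-TBS ether of 12 | CC(=O)O[C@H]1C[C@H](Br)C(C)(C)O[C@@]1(C)[C@H]1CCC(=O)C[C@H]1O[Si](C)(C)C(C)(C)C | intermediate
14 | lithium C3′=C4′ enolate of 13 | CC(=O)O[C@H]1C[C@H](Br)C(C)(C)O[C@@]1(C)[C@H]1CC=C(O[Li])C[C@H]1O[Si](C)(C)C(C)(C)C | intermediate (not isolated)
15 | C3′=C4′ enol triflate of 13 | CC(=O)O[C@H]1C[C@H](Br)C(C)(C)O[C@@]1(C)[C@H]1CC=C(OS(=O)(=O)C(F)(F)F)C[C@H]1O[Si](C)(C)C(C)(C)C | intermediate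
16 | (2S,3S,5S)-5-bromo-2-[(1S,6R)-6-(tert-butyldimethylsilyloxy)-4-methylcyclohex-3-en-1-yl]-2,6,6-trimethyloxan-3-yl acetate | CC(=O)O[C@H]1C[C@H](Br)C(C)(C)O[C@@]1(C)[C@H]1CC=C(C)C[C@H]1O[Si](C)(C)C(C)(C)C | intermediate
17 | (2S,3S,5S)-5-bromo-2-[(1S,2R,4R,5S)-2-(tert-butyldimethylsilyloxy)-4,5-dihydroxy-4-methylcyclohexyl]-2,6,6-trimethyloxan-3-yl acetate | CC(=O)O[C@H]1C[C@H](Br)C(C)(C)O[C@@]1(C)[C@H]1C[C@H](O)[C@](C)(O)C[C@H]1O[Si](C)(C)C(C)(C)C | intermediate
18 | 3′,4′-cyclic sulfite of 17 | CC(=O)O[C@H]1C[C@H](Br)C(C)(C)O[C@@]1(C)[C@H]1C[C@@H]2OS(=O)O[C@]2(C)C[C@H]1O[Si](C)(C)C(C)(C)C | intermediate (not isolated)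
19 | 3′,4′-cyclic sulfate of 17 | CC(=O)O[C@H]1C[C@H](Br)C(C)(C)O[C@@]1(C)[C@H]1C[C@@H]2OS(=O)(=O)O[C@]2(C)C[C@H]1O[Si](C)(C)C(C)(C)C | intermediate
20 | lithium salt of the C4′ sulfate monoester of the (3′R)-bromide | CC(=O)O[C@H]1C[C@H](Br)C(C)(C)O[C@@]1(C)[C@H]1C[C@@H](Br)[C@](C)(OS(=O)(=O)[O-])C[C@H]1O[Si](C)(C)C(C)(C)C.[Li+] | intermediate (not isolated)
21 | (2S,3S,5S)-5-bromo-2-[(1S,2R,4R,5R)-5-bromo-2-(tert-butyldimethylsilyloxy)-4-hydroxy-4-methylcyclohexyl]-2,6,6-trimethyloxan-3-yl acetate | CC(=O)O[C@H]1C[C@H](Br)C(C)(C)O[C@@]1(C)[C@H]1C[C@@H](Br)[C@](C)(O)C[C@H]1O[Si](C)(C)C(C)(C)C | intermediate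
22 | C4′ chlorosulfite of 21 | CC(=O)O[C@H]1C[C@H](Br)C(C)(C)O[C@@]1(C)[C@H]1C[C@@H](Br)[C@](C)(OS(=O)Cl)C[C@H]1O[Si](C)(C)C(C)(C)C | intermediate (not isolated)
23 | 6′-O-TBS ether of the target | CC(=O)O[C@H]1C[C@H](Br)C(C)(C)O[C@@]1(C)[C@H]1C[C@@H](Br)[C@](C)(Cl)C[C@H]1O[Si](C)(C)C(C)(C)C | intermediate
24 | CNP0166766.1 | CC(=O)O[C@H]1C[C@H](Br)C(C)(C)O[C@@]1(C)[C@H]1C[C@@H](Br)[C@](C)(Cl)C[C@H]1O | target

**Step count and risks**
Total steps: 14. Longest linear sequence: 14 (from sulcatone; allyl bromide and methyl vinyl ketone are commercial).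

Step 6 (key step). The enamine carbon is neopentylic, so the Michael addition may be slow. The enamine may also expel the ring oxygen from C2 (β-alkoxy elimination, opening the oxane), the catalyst may be mismatched with the C2 centre, and the ketol may dehydrate or close with the C6′ oxygen equatorial. Fallback, with C1′ set by an oxazolidinone auxiliary: setting out from 9, Pinnick oxidation should give 2-[(2S,3S,5S)-3-acetoxy-5-bromo-2,6,6-trimethyloxan-2-yl]acetic acid F1. Activation as the pivalic mixed anhydride and acylation of lithiated (R)-4-benzyloxazolidin-2-one should give the N-acyl oxazolidinone F2. Its chlorotitanium Z-enolate (TiCl4, i-Pr2NEt, CH2Cl2) should add to 10 anti to the benzyl group to give the Michael adduct F3. LiSEt should convert the imide into the S-ethyl thioester F4, and Fukuyama reduction (Et3SiH, Pd/C) should give 11, which D-proline in DMSO closes as in step 6; the route is rejoined at 12.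

Step 13. The β-bromine retards C–O ionisation, so the chlorosulfite may collapse by elimination, the bridged cation may lose Br+, or HCl may strip the silyl ether before substitution. Fallback, reaching the same bromine-bridged cation from the alkene instead of the alcohol: setting out from 16, anti-bromochlorination with tetrabutylammonium dichlorobromate (CH2Cl2, −78 °C) puts chloride on the tertiary carbon. 23 would have to be separated from the diaxial adduct formed through the lower-face bromonium; the axial C6′ silyloxy group, which obstructs axial chloride entry at C4′, should reduce the share of that adduct. The route is rejoined at 23; no new compound (F0).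

Step 4. 5-exo closure may compete with 6-endo closure, and the two alkene faces may be poorly discriminated, giving the C5 epimer. Fallback, replacing the acetate by a bulky silyl ether as the control element (next to the quaternary C2 it should take the axial site in the chair and so direct bromine trans to it): setting out from 5, selective silylation of the secondary hydroxyl (TBSOTf, 2,6-lutidine, −78 °C) should give (4S,5S)-5-(tert-butyldimethylsilyloxy)-4,8-dimethylnona-1,7-dien-4-ol F5. TBCO cyclisation should give the bromo-oxane silyl ether F6, HF·pyridine the alcohol (2S,3S,5S)-5-bromo-2,6,6-trimethyl-2-(prop-2-en-1-yl)oxan-3-ol F7, and acetylation (Ac2O, DMAP, pyridine) returns to 7.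

**Further compounds**
F1 | step 6 | 2-[(2S,3S,5S)-3-acetoxy-5-bromo-2,6,6-trimethyloxan-2-yl]acetic acid | CC(=O)O[C@H]1C[C@H](Br)C(C)(C)O[C@@]1(C)CC(=O)O
F2 | step 6 | (4R)-3-{2-[(2S,3S,5S)-3-acetoxy-5-bromo-2,6,6-trimethyloxan-2-yl]acetyl}-4-benzyl-1,3-oxazolidin-2-one | CC(=O)O[C@H]1C[C@H](Br)C(C)(C)O[C@@]1(C)CC(=O)N1[C@H](Cc2ccccc2)COC1=O
F3 | step 6 | (4R)-3-{(2R)-2-[(2S,3S,5S)-3-acetoxy-5-bromo-2,6,6-trimethyloxan-2-yl]-5-oxohexanoyl}-4-benzyl-1,3-oxazolidin-2-one | CC(=O)O[C@H]1C[C@H](Br)C(C)(C)O[C@@]1(C)[C@@H](CCC(C)=O)C(=O)N1[C@H](Cc2ccccc2)COC1=O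
F4 | step 6 | S-ethyl (2R)-2-[(2S,3S,5S)-3-acetoxy-5-bromo-2,6,6-trimethyloxan-2-yl]-5-oxohexanethioate | CC(=O)O[C@H]1C[C@H](Br)C(C)(C)O[C@@]1(C)[C@@H](CCC(C)=O)C(=O)SCC
F0 | step 13 | none | none
F5 | step 4 | (4S,5S)-5-(tert-butyldimethylsilyloxy)-4,8-dimethylnona-1,7-dien-4-ol | C=CC[C@](C)(O)[C@@H](O[Si](C)(C)C(C)(C)C)CC=C(C)C
F6 | step 4 | tert-butyl{[(2S,3S,5S)-5-bromo-2,6,6-trimethyl-2-(prop-2-en-1-yl)oxan-3-yl]oxy}dimethylsilane | CC(C)(C)[Si](C)(C)O[C@H]1C[C@H](Br)C(C)(C)O[C@@]1(C)CC=C
F7 | step 4 | (2S,3S,5S)-5-bromo-2,6,6-trimethyl-2-(prop-2-en-1-yl)oxan-3-ol | O[C@H]1C[C@H](Br)C(C)(C)O[C@@]1(C)CC=C
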